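Ring A is built last. Its C5(OH)–C6(prenyl)–C7(OH)–C8(H) unit is the chain C1–C4 of a 2-prenyl-1,3-dioxygenated butadiene, and C4a=C8a is the enol ether double bond of a 2,3-dihydropyran-4-one. One Diels–Alder/aromatisation therefore forms C4a–C5 and C8–C8a and delivers the whole 6-prenylphloroglucinol ring with fixed regiochemistry, without touching C3. The dienophile is a (3R)-3-aryl-5-(phenylsulfinyl)-2,3-dihydropyran-4-one that already carries the geranyl chain and a silyl-protected phenol. Its C3 centre comes from an auxiliary-controlled hydroxymethylation, and the sulfinyl group both activates the alkene and leaves as sulfenic acid.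

Key step: step 11

Abbreviations: Ar = 3-[(2E)-3,7-dimethylocta-2,6-dien-1-yl]-4-[(triisopropylsilyl)oxy]phenyl; TIPS = triisopropylsilyl; prenyl = 3-methylbut-2-en-1-yl; geranyl = (2E)-3,7-dimethylocta-2,6-dien-1-yl.

Remark (sulfur): the sulfinyl sulfur is a stereocentre, so a 5-(phenylsulfinyl) dienophile is one stereoisomer only if sulfur is defined; because sulfur is lost in the key step, racemic methyl phenyl sulfoxide is used on purpose and the sulfinyl compounds are carried as pairs of sulfur epimers, each (R) at carbon.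

Remark (protecting group): the ring-B phenol is carried as a TIPS ether and not as an acetal, so the last step is a buffered fluoride cleavage and the enolisable C3–H and the prenyl/geranyl–phenol pairs never meet strong acid or base.

Remark (order of events): 3-bromo-4-hydroxyphenylacetic acid is taken as the commercial starting material, and the geranyl chain is attached only after the TiCl4-mediated hydroxymethylation, because activated formaldehyde would attack its trisubstituted alkenes.

Remark (alkene geometry): the geometry of the silyl enol ether and ketene acetal double bonds of the diene and its precursor is not controlled and is not needed.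

**Step 1**
Reactants: 1 3-bromo-4-hydroxyphenylacetic acid; 2 chlorotriisopropylsilane
Product: 4 [3-bromo-4-(triisopropylsilyloxy)phenyl]acetic acid, via bis-silylated silyl ester 3 (not isolated)
Conditions: TIPSCl (2.2 equiv), imidazole, DMF, rt; then K2CO3, THF–MeOH–H2O, 0 °C; work-up at pH 4
Reagents that add atoms: chlorotriisopropylsilane, CC(C)[Si](Cl)(C(C)C)C(C)C
Why: Imidazole-mediated O-silylation of both acidic hydroxyls followed by selective hydrolysis of the labile silyl ester should leave the hindered aryl silyl ether, which tolerates TiCl4, AlMe3, the palladium coupling and carbanions.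

**Step 2**
Reactants: 4 [3-bromo-4-(triisopropylsilyloxy)phenyl]acetic acid; 5 pivaloyl chloride; 6 (4S)-4-benzyl-1,3-oxazolidin-2-one
Product: 8 (4S)-4-benzyl-3-{[3-bromo-4-(triisopropylsilyloxy)phenyl]acetyl}-1,3-oxazolidin-2-one, via mixed pivalic anhydride 7 (not isolated)
Conditions: t-BuCOCl, Et3N, THF, −20 °C; then 6, LiCl, −20 °C → rt
Reagents that add atoms: (4S)-4-benzyl-1,3-oxazolidin-2-one, O=C1OC[C@H](Cc2ccccc2)N1
Why: N-Acylation of the Evans oxazolidinone through the mixed pivalic anhydride (LiCl/Et3N variant), the nucleophile attacking the unhindered arylacetyl carbonyl.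

**Step 3**
Reactants: 8 (4S)-4-benzyl-3-{[3-bromo-4-(triisopropylsilyloxy)phenyl]acetyl}-1,3-oxazolidin-2-one; 9 1,3,5-trioxane
Product: 10 (4S)-4-benzyl-3-{(2R)-2-[3-bromo-4-(triisopropylsilyloxy)phenyl]-3-hydroxypropanoyl}-1,3-oxazolidin-2-one
Conditions: TiCl4, i-Pr2NEt, CH2Cl2, 0 °C; then 9, TiCl4, 0 °C; aq. NH4Cl
Reagents that add atoms: 1,3,5-trioxane, C1OCOCO1
Why: Evans aldol-type hydroxymethylation, in which the chelated chlorotitanium Z-enolate is attacked by TiCl4-activated formaldehyde on the face opposite the C4 benzyl group of the auxiliary, which sets the (R) centre that becomes C3 while no alkene is yet present to react with the activated formaldehyde.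

**Step 4**
Reactants: 10 (4S)-4-benzyl-3-{(2R)-2-[3-bromo-4-(triisopropylsilyloxy)phenyl]-3-hydroxypropanoyl}-1,3-oxazolidin-2-one; 11 N,O-dimethylhydroxylamine hydrochloride
Product: 12 (2R)-2-[3-bromo-4-(triisopropylsilyloxy)phenyl]-3-hydroxy-N-methoxy-N-methylpropanamide
Conditions: MeNH(OMe)·HCl, AlMe3, CH2Cl2, −10 → 20 °C; aq. potassium sodium tartrate
Reagents that add atoms: N,O-dimethylhydroxylamine hydrochloride, CNOC.Cl
Why: Weinreb transamination of the imide with the aluminium amide made from AlMe3 and the amine hydrochloride, delivered to the exocyclic carbonyl through the aluminium alkoxide of the β-hydroxyl under non-basic conditions that leave the α-aryl centre intact.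

**Step 5**
Reactants: 12 (2R)-2-[3-bromo-4-(triisopropylsilyloxy)phenyl]-3-hydroxy-N-methoxy-N-methylpropanamide; 13 bis(pinacolato)diboron; 14 geranyl bromide
Product: 16 (2R)-2-{3-[(2E)-3,7-dimethylocta-2,6-dien-1-yl]-4-(triisopropylsilyloxy)phenyl}-3-hydroxy-N-methoxy-N-methylpropanamide, via aryl pinacol boronate 15 (not isolated)
Conditions: 13, PdCl2(dppf) (5 mol %), KOAc, 1,4-dioxane, 85 °C; then 14, K3PO4, H2O, 50 °C
Reagents that add atoms: geranyl bromide, CC(C)=CCC/C(C)=C/CBr
Why: One-pot Miyaura borylation and Suzuki–Miyaura allylation, in which the π-geranylpalladium species formed from the allylic bromide should couple with the aryl boronate at its unsubstituted terminus with retention of the E geometry, while acetate and phosphate are too weak to epimerise an α-aryl amide.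

**Step 6**
Reactants: 16 (2R)-2-{3-[(2E)-3,7-dimethylocta-2,6-dien-1-yl]-4-(triisopropylsilyloxy)phenyl}-3-hydroxy-N-methoxy-N-methylpropanamide; 17 methyl phenyl sulfoxide
Product: 18 (3R)-3-Ar-4-hydroxy-1-(phenylsulfinyl)butan-2-one (both sulfur epimers; used without chromatography)
Conditions: 17 (3.5 equiv), LiN(i-Pr)2 (3.3 equiv), THF, −78 °C; add 16, −78 → −50 °C; AcOH, −78 °C
Reagents that add atoms: methyl phenyl sulfoxide, CS(=O)c1ccccc1
Why: Acylation of the α-sulfinyl carbanion by the Weinreb amide, in which the first equivalent forms the alkoxide that suppresses α-deprotonation and the chelated tetrahedral adduct releases the ketone only in the cold acidic quench, so the new ketone never meets base.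

**Step 7**
Reactants: 18 (3R)-3-Ar-4-hydroxy-1-(phenylsulfinyl)butan-2-one; 19 N,N-dimethylformamide dimethyl acetal
Product: 21 (3R)-3-{3-[(2E)-3,7-dimethylocta-2,6-dien-1-yl]-4-(triisopropylsilyloxy)phenyl}-5-(phenylsulfinyl)-2,3-dihydro-4H-pyran-4-one (both sulfur epimers), via dimethylaminomethylene enaminone 20 (not isolated)
Conditions: Me2NCH(OMe)2, toluene, 0 → 25 °C; then AcOH (1.5 equiv), 40 °C, evaporation under reduced pressure
Reagents that add atoms: N,N-dimethylformamide dimethyl acetal, COC(OC)N(C)C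
Why: Enaminone annulation, in which the amide acetal condenses with the CH2 flanked by C=O and S=O to give 20, whose primary hydroxyl adds 6-endo-trig to the enaminone carbon and expels Me2NH (the sequence that converts 2-hydroxyaryl β-keto sulfoxides into 3-sulfinylchromones), C3 being spared because the doubly activated methylene is the only carbon acid engaged.

**Step 8**
Reactants: 22 methyl acetoacetate; 23 prenyl bromide
Product: 24 methyl 2-acetyl-5-methylhex-4-enoate
Conditions: K2CO3, acetone, reflux (22 in excess)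
Reagents that add atoms: prenyl bromide, CC(C)=CCBr
Why: SN2 C-alkylation of the acetoacetate enolate with the allylic bromide.

**Step 9**
Reactants: 24 methyl 2-acetyl-5-methylhex-4-enoate; 25 chlorotrimethylsilane
Product: 26 methyl 2-(3-methylbut-2-en-1-yl)-3-(trimethylsilyloxy)but-2-enoate
Conditions: Me3SiCl, Et3N, hexane, rt
Reagents that add atoms: chlorotrimethylsilane, C[Si](C)(C)Cl
Why: O-Silylation of the enol form of the β-keto ester with Me3SiCl/Et3N gives the mono silyl enol ether.

**Step 10**
Reactants: 26 methyl 2-(3-methylbut-2-en-1-yl)-3-(trimethylsilyloxy)but-2-enoate; 25 chlorotrimethylsilane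
Product: 27 1-methoxy-2-(3-methylbut-2-en-1-yl)-1,3-bis(trimethylsilyloxy)buta-1,3-diene (used fresh)
Conditions: LiN(i-Pr)2, THF, −78 °C; Me3SiCl, −78 → 0 °C
Reagents that add atoms: chlorotrimethylsilane, C[Si](C)(C)Cl
Why: γ-Deprotonation of the vinylogous ester by LiN(i-Pr)2 and O-silylation of the extended enolate give the 1-alkoxy-1,3-bis(silyloxy)diene.

**Step 11**
Reactants: 21 (3R)-3-Ar-5-(phenylsulfinyl)-2,3-dihydro-4H-pyran-4-one; 27 1-methoxy-2-prenyl-1,3-bis(trimethylsilyloxy)buta-1,3-diene
Product: 30 (3R)-3-{3-[(2E)-3,7-dimethylocta-2,6-dien-1-yl]-4-(triisopropylsilyloxy)phenyl}-5,7-dihydroxy-6-(3-methylbut-2-en-1-yl)-2,3-dihydro-4H-chromen-4-one, via cycloadduct 28 (not isolated), via dihydroarene ketal 29 (not isolated)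
Conditions: 27 (3 equiv), toluene, 25 → 70 °C, under argon; then 0.1 M HCl, THF–H2O, 0 °C
Reagents that add atoms: diene 27, COC(O[Si](C)(C)C)=C(CC=C(C)C)C(=C)O[Si](C)(C)C
Why: Proposed new method: the electron-rich diene 27 and the C5=C6 bond of 21, made electron-poor by the carbonyl and sulfinyl groups on C5, should combine in a normal-demand, asynchronous [4+2] cycloaddition to the cis-fused adduct 28, in which S(O)Ph on C4a and H on C8a are cis, so that thermal syn elimination of PhSOH gives 29; mild acid then hydrolyses the mixed ketal and the silyl enol ether, and the dione tautomerises to the 5,7-dihydroxy arene. The closest known reaction type is the Diels–Alder/aromatisation of 1-alkoxy-1,3-bis(silyloxy)butadienes with 3-sulfinyl- or 3-halochromones, haloquinones and alkynones; the non-benzo, C3-stereogenic 2,3-dihydropyran-4-one is the new substrate class. Ring A closes by an intermolecular [4+2] cycloaddition that forms C4a–C5 and C8–C8a and gives a six-membered carbocycle. No stereocentre of 28 survives aromatisation, and C3 is only carried through, since the medium is neutral until the short, cold acid work-up. The step needs regioselectivity, which is secured because the most nucleophilic diene terminus (its CH2 carbon) meets the only electrophilic alkene carbon, C6 of 21 (β to both acceptors), so that the ketene acetal carbon ends on C4a and the prenyl group is locked at C6. It also needs chemoselectivity over the unactivated trisubstituted alkenes, and the excess of 27 silylates the sulfenic acid before it can react elsewhere.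

**Step 12**
Reactants: 30 (3R)-3-Ar-5,7-dihydroxy-6-prenyl-2,3-dihydro-4H-chromen-4-one
Product: 31 (3R)-3-{3-[(2E)-3,7-dimethylocta-2,6-dien-1-yl]-4-hydroxyphenyl}-5,7-dihydroxy-6-(3-methylbut-2-en-1-yl)-2,3-dihydro-4H-chromen-4-one (CNP0165005.1)
Conditions: Bu4NF (1.2 equiv), AcOH (1.5 equiv), THF, 0 °C
Reagents that add atoms: none
Why: Fluoride cleavage of the aryl silyl ether, buffered by acetic acid so that the phenoxide is protonated at once and neither base at C3–H nor acid at the prenyl- and geranyl-phenol pairs intervenes.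

**Compound list** (Ar as defined above)

1 | 3-bromo-4-hydroxyphenylacetic acid | OC(=O)Cc1ccc(O)c(Br)c1 | starting material
2 | chlorotriisopropylsilane | CC(C)[Si](Cl)(C(C)C)C(C)C | starting material
3 | triisopropylsilyl [3-bromo-4-(triisopropylsilyloxy)phenyl]acetate (formed in the flask) | CC(C)[Si](OC(=O)Cc1ccc(O[Si](C(C)C)(C(C)C)C(C)C)c(Br)c1)(C(C)C)C(C)C | intermediate
4 | [3-bromo-4-(triisopropylsilyloxy)phenyl]acetic acid | OC(=O)Cc1ccc(O[Si](C(C)C)(C(C)C)C(C)C)c(Br)c1 | intermediate
5 | pivaloyl chloride | CC(C)(C)C(Cl)=O | starting material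
6 | (4S)-4-benzyl-1,3-oxazolidin-2-one | O=C1OC[C@H](Cc2ccccc2)N1 | starting material
7 | [3-bromo-4-(triisopropylsilyloxy)phenyl]acetic pivalic anhydride (formed in the flask) | CC(C)(C)C(=O)OC(=O)Cc1ccc(O[Si](C(C)C)(C(C)C)C(C)C)c(Br)c1 | intermediate
8 | (4S)-4-benzyl-3-{[3-bromo-4-(triisopropylsilyloxy)phenyl]acetyl}-1,3-oxazolidin-2-one | O=C1OC[C@H](Cc2ccccc2)N1C(=O)Cc1ccc(O[Si](C(C)C)(C(C)C)C(C)C)c(Br)c1 | intermediate
9 | 1,3,5-trioxane | C1OCOCO1 | starting material
10 | (4S)-4-benzyl-3-{(2R)-2-[3-bromo-4-(triisopropylsilyloxy)phenyl]-3-hydroxypropanoyl}-1,3-oxazolidin-2-one | O=C1OC[C@H](Cc2ccccc2)N1C(=O)[C@@H](CO)c1ccc(O[Si](C(C)C)(C(C)C)C(C)C)c(Br)c1 | intermediate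
11 | N,O-dimethylhydroxylamine hydrochloride | CNOC.Cl | starting material
12 | (2R)-2-[3-bromo-4-(triisopropylsilyloxy)phenyl]-3-hydroxy-N-methoxy-N-methylpropanamide | CON(C)C(=O)[C@@H](CO)c1ccc(O[Si](C(C)C)(C(C)C)C(C)C)c(Br)c1 | intermediate
13 | bis(pinacolato)diboron | CC1(C)OB(OC1(C)C)B1OC(C)(C)C(C)(C)O1 | starting material
14 | geranyl bromide, (2E)-1-bromo-3,7-dimethylocta-2,6-diene | CC(C)=CCC/C(C)=C/CBr | starting material
15 | (2R)-3-hydroxy-N-methoxy-N-methyl-2-[3-(4,4,5,5-tetramethyl-1,3,2-dioxaborolan-2-yl)-4-(triisopropylsilyloxy)phenyl]propanamide (formed in the flask) | CON(C)C(=O)[C@@H](CO)c1ccc(O[Si](C(C)C)(C(C)C)C(C)C)c(B2OC(C)(C)C(C)(C)O2)c1 | intermediate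
16 | (2R)-2-{3-[(2E)-3,7-dimethylocta-2,6-dien-1-yl]-4-(triisopropylsilyloxy)phenyl}-3-hydroxy-N-methoxy-N-methylpropanamide | CC(C)=CCC/C(C)=C/Cc1cc([C@H](CO)C(=O)N(C)OC)ccc1O[Si](C(C)C)(C(C)C)C(C)C | intermediate
17 | methyl phenyl sulfoxide (racemic) | CS(=O)c1ccccc1 | starting material
18 | (3R)-3-Ar-4-hydroxy-1-(phenylsulfinyl)butan-2-one (both epimers at sulfur) | CC(C)=CCC/C(C)=C/Cc1cc([C@H](CO)C(=O)CS(=O)c2ccccc2)ccc1O[Si](C(C)C)(C(C)C)C(C)C | intermediate
19 | N,N-dimethylformamide dimethyl acetal | COC(OC)N(C)C | starting material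
20 | (4R)-4-Ar-1-(dimethylamino)-5-hydroxy-2-(phenylsulfinyl)pent-1-en-3-one (formed in the flask; both epimers at sulfur, alkene geometry open) | CC(C)=CCC/C(C)=C/Cc1cc([C@H](CO)C(=O)C(=CN(C)C)S(=O)c2ccccc2)ccc1O[Si](C(C)C)(C(C)C)C(C)C | intermediate
21 | (3R)-3-{3-[(2E)-3,7-dimethylocta-2,6-dien-1-yl]-4-(triisopropylsilyloxy)phenyl}-5-(phenylsulfinyl)-2,3-dihydro-4H-pyran-4-one (both epimers at sulfur) | CC(C)=CCC/C(C)=C/Cc1cc([C@@H]2COC=C(S(=O)c3ccccc3)C2=O)ccc1O[Si](C(C)C)(C(C)C)C(C)C | intermediate
22 | methyl acetoacetate | COC(=O)CC(C)=O | starting material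
23 | prenyl bromide, 1-bromo-3-methylbut-2-ene | CC(C)=CCBr | starting material
24 | methyl 2-acetyl-5-methylhex-4-enoate (racemic, enolisable centre) | COC(=O)C(CC=C(C)C)C(C)=O | intermediate
25 | chlorotrimethylsilane | C[Si](C)(C)Cl | starting material
26 | methyl 2-(3-methylbut-2-en-1-yl)-3-(trimethylsilyloxy)but-2-enoate (double-bond isomers) | COC(=O)C(CC=C(C)C)=C(C)O[Si](C)(C)C | intermediate
27 | 1-methoxy-2-(3-methylbut-2-en-1-yl)-1,3-bis(trimethylsilyloxy)buta-1,3-diene (ketene acetal geometry open) | COC(O[Si](C)(C)C)=C(CC=C(C)C)C(=C)O[Si](C)(C)C | intermediate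
28 | (3R)-3-Ar-5-methoxy-6-prenyl-4a-(phenylsulfinyl)-5,7-bis(trimethylsilyloxy)-2,3,4a,5,8,8a-hexahydro-4H-chromen-4-one (formed in the flask; cis ring fusion, mixture at C4a, C5, C8a and sulfur) | CC(C)=CCC/C(C)=C/Cc1cc([C@@H]2COC3CC(O[Si](C)(C)C)=C(CC=C(C)C)C(OC)(O[Si](C)(C)C)C3(S(=O)c4ccccc4)C2=O)ccc1O[Si](C(C)C)(C(C)C)C(C)C | intermediate
29 | (3R)-3-Ar-5-methoxy-6-prenyl-5,7-bis(trimethylsilyloxy)-2,3,5,8-tetrahydro-4H-chromen-4-one (formed in the flask; mixture at C5) | CC(C)=CCC/C(C)=C/Cc1cc([C@@H]2COC3=C(C2=O)C(OC)(O[Si](C)(C)C)C(CC=C(C)C)=C(O[Si](C)(C)C)C3)ccc1O[Si](C(C)C)(C(C)C)C(C)C | intermediate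
30 | (3R)-3-{3-[(2E)-3,7-dimethylocta-2,6-dien-1-yl]-4-(triisopropylsilyloxy)phenyl}-5,7-dihydroxy-6-(3-methylbut-2-en-1-yl)-2,3-dihydro-4H-chromen-4-one | CC(C)=CCC/C(C)=C/Cc1cc([C@@H]2COc3cc(O)c(CC=C(C)C)c(O)c3C2=O)ccc1O[Si](C(C)C)(C(C)C)C(C)C | intermediate
31 | (3R)-3-{3-[(2E)-3,7-dimethylocta-2,6-dien-1-yl]-4-hydroxyphenyl}-5,7-dihydroxy-6-(3-methylbut-2-en-1-yl)-2,3-dihydro-4H-chromen-4-one | CC(C)=CCC/C(C)=C/Cc1cc([C@@H]2COc3cc(O)c(CC=C(C)C)c(O)c3C2=O)ccc1O | target

**Step count**

Total: 12 steps. Longest linear sequence: 9 steps (steps 1–7, 11 and 12). The diene branch (steps 8–10) has 3 steps.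

**Steps most likely to fail**

Step 11 (new method). The push–pull alkene may react so slowly that the diene decomposes first. Addition may stop at a stepwise Michael adduct that opens the pyranone by β-elimination of O1. C3 may epimerise by thermal enolisation, or aromatisation may stall at the ketal stage. The fallback uses known chemistry only: ring A is brought in as a preformed, mirror-symmetric phenol, so that regiochemistry is fixed by symmetry, and ring C is closed by a Parham cyclisation. It sets out from 16 (with commercial phloroglucinol) and comes back to the route at 30. Phloroglucinol with MOMCl (2 equiv) and i-Pr2NEt gives 3,5-bis(methoxymethoxy)phenol F1, and silylation (TIPSCl, imidazole) gives [3,5-bis(methoxymethoxy)phenoxy]triisopropylsilane F2. Directed lithiation between the two acetal groups (n-BuLi, THF, 0 °C), transmetalation with CuI and alkylation with prenyl bromide give [3,5-bis(methoxymethoxy)-4-prenylphenoxy]triisopropylsilane F3. Bu4NF frees 3,5-bis(methoxymethoxy)-4-prenylphenol F4, whose two ortho positions are equivalent. Mono-iodination (I2, NaHCO3, THF–H2O, 0 °C) gives 2-iodo-3,5-bis(methoxymethoxy)-4-prenylphenol F5. Mitsunobu etherification of the primary alcohol of 16 with this phenol (PPh3, DIAD, toluene) gives the aryl ether F6. Iodine–lithium exchange (t-BuLi, THF, −90 °C) and attack of the aryllithium on the Weinreb amide close ring C as the 5,7-bis(methoxymethyl) ether F7. Dilute HCl in MeOH removes the two acetals and gives 30; the acid exposure that the main route avoids is accepted here and kept short.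

Step 7. The liberated dimethylamine may erode the configuration at C3 or re-open the ring, the sequence may stop at enaminone 20, or the β-hydroxy ketone 18 may dehydrate before it is engaged. The fallback introduces sulfur after the ring carbons; it sets out from 16 and comes back at 21. Ethynylmagnesium bromide (4 equiv, THF, 0 °C; NaHSO4 quench) gives the hydroxy ynone F8. Diethylamine adds at 0 °C to give the E-enaminone F9. N-(Phenylthio)succinimide sulfenylates its nucleophilic α-carbon to give the thio-enaminone F10. On addition of AcOH this loses diethylamine and closes to the 5-(phenylthio)dihydropyranone F11, the enaminone route known for 3-sulfenylchromones. NaIO4 in aqueous MeOH oxidises sulfur only and gives 21.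

Step 5. The hindered ortho-silyloxy boronate may protodeboronate. Coupling may occur at the tertiary allyl terminus, the E alkene may partly isomerise through the π-allyl complex, or geranyl bromide may solvolyse. The fallback reverses the polarity of the coupling and needs no boron intermediate and no base. Migita–Kosugi–Stille coupling of bromide 12 with (E)-geranyltributylstannane (Pd2(dba)3, P(t-Bu)3, toluene, 80 °C) leads from 12 directly to 16 and makes no new intermediate.

**Further compounds**

F1 | step 11 | 3,5-bis(methoxymethoxy)phenol | COCOc1cc(O)cc(OCOC)c1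
F2 | step 11 | [3,5-bis(methoxymethoxy)phenoxy]triisopropylsilane | COCOc1cc(OCOC)cc(O[Si](C(C)C)(C(C)C)C(C)C)c1
F3 | step 11 | [3,5-bis(methoxymethoxy)-4-(3-methylbut-2-en-1-yl)phenoxy]triisopropylsilane | COCOc1cc(O[Si](C(C)C)(C(C)C)C(C)C)cc(OCOC)c1CC=C(C)C
F4 | step 11 | 3,5-bis(methoxymethoxy)-4-(3-methylbut-2-en-1-yl)phenol | COCOc1cc(O)cc(OCOC)c1CC=C(C)C
F5 | step 11 | 2-iodo-3,5-bis(methoxymethoxy)-4-(3-methylbut-2-en-1-yl)phenol | COCOc1cc(O)c(I)c(OCOC)c1CC=C(C)C
F6 | step 11 | (2R)-2-Ar-3-[2-iodo-3,5-bis(methoxymethoxy)-4-(3-methylbut-2-en-1-yl)phenoxy]-N-methoxy-N-methylpropanamide | CC(C)=CCC/C(C)=C/Cc1cc([C@H](COc2cc(OCOC)c(CC=C(C)C)c(OCOC)c2I)C(=O)N(C)OC)ccc1O[Si](C(C)C)(C(C)C)C(C)C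
F7 | step 11 | (3R)-3-Ar-5,7-bis(methoxymethoxy)-6-(3-methylbut-2-en-1-yl)-2,3-dihydro-4H-chromen-4-one | CC(C)=CCC/C(C)=C/Cc1cc([C@@H]2COc3cc(OCOC)c(CC=C(C)C)c(OCOC)c3C2=O)ccc1O[Si](C(C)C)(C(C)C)C(C)C
F8 | step 7 | (4R)-4-Ar-5-hydroxypent-1-yn-3-one | CC(C)=CCC/C(C)=C/Cc1cc([C@H](CO)C(=O)C#C)ccc1O[Si](C(C)C)(C(C)C)C(C)C
F9 | step 7 | (1E,4R)-4-Ar-1-(diethylamino)-5-hydroxypent-1-en-3-one | CC(C)=CCC/C(C)=C/Cc1cc([C@H](CO)C(=O)/C=C/N(CC)CC)ccc1O[Si](C(C)C)(C(C)C)C(C)C
F10 | step 7 | (4R)-4-Ar-1-(diethylamino)-5-hydroxy-2-(phenylthio)pent-1-en-3-one | CC(C)=CCC/C(C)=C/Cc1cc([C@H](CO)C(=O)C(Sc2ccccc2)=CN(CC)CC)ccc1O[Si](C(C)C)(C(C)C)C(C)C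
F11 | step 7 | (3R)-3-Ar-5-(phenylthio)-2,3-dihydro-4H-pyran-4-one | CC(C)=CCC/C(C)=C/Cc1cc([C@@H]2COC=C(Sc3ccccc3)C2=O)ccc1O[Si](C(C)C)(C(C)C)C(C)C
F0 | step 5 | none | none
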